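The seven-membered ring (C1, C5–C10) is reached by a one-carbon ring expansion that exploits its homoallylic array C6(O)–C7H2–C8(CH3)=C9. The precursor is a cyclopentane-annulated 1-methylbicyclo[4.1.0]heptane: six-membered ring C1–C5–C6–C8–C9–C10, C7 as the cyclopropane methylene across C6–C8, and a methoxy leaving group at C9. Acid ionisation at C9 cleaves the C6–C8 bond and water enters at C6 with inversion. One operation thus gives the cycloheptene, the C8=C9 double bond and the C6 carbinol stereocentre. A single CBS-set carbinol is relayed to C1 by Claisen rearrangement; the cyclopropane face, C5 and C4 follow by substrate control.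

Key step: step 11

Remark: daucane numbering is used for the target and all intermediates (C1 quaternary carbon with C15H3; C2, C3; C4 carbinol carbon with isopropyl; C5 ring-fusion CH; C6 ester carbon; C7; C8 with C14H3; C9; C10), β is the face of C15H3, and the SMILES is read as (3R,3aS,4R,8aR) in azulene numbering, i.e. C15H3, C4–OH and C6–O on the β face and H5 on the α face.

Step 1
Reactants: 1 2-bromo-3-methylcyclopent-2-en-1-one
Product: 2 (R)-2-bromo-3-methylcyclopent-2-en-1-ol
Conditions: BH3·SMe2 (0.7 equiv), (S)-1-methyl-3,3-diphenyltetrahydro-1H,3H-pyrrolo[1,2-c][1,3,2]oxazaborole (10 mol%), THF, −20 °C; MeOH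
Reagents that add atoms: none
Why: CBS reduction: the borane-loaded (S)-oxazaborolidine binds the carbonyl anti to the larger bromoalkenyl arm and delivers hydride to one enantioface, which should set the (R)-carbinol at the future C4 as the only source of absolute configuration (this centre is used for chirality transfer and later becomes sp2).

Step 2
Reactants: 2 (R)-2-bromo-3-methylcyclopent-2-en-1-ol
Product: 3 ethyl 2-[(1R)-2-bromo-1-methylcyclopent-2-en-1-yl]acetate
Conditions: CH3C(OEt)3 (6 equiv), EtCO2H (10 mol%), xylene, 140 °C, EtOH distilled off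
Reagents that add atoms: triethyl orthoacetate, CC(OCC)(OCC)OCC
Why: Johnson–Claisen rearrangement: the mixed ketene acetal undergoes a suprafacial [3,3] shift across the cyclopentene, so the C1–C10 bond forms on the ring face that carried the C4–O bond, transferring the carbinol chirality to the quaternary C1 and leaving the bromide on the new C4=C5 double bond.

Step 3
Reactants: 3 ethyl 2-[(1R)-2-bromo-1-methylcyclopent-2-en-1-yl]acetate
Product: 5 1-[(1R)-2-bromo-1-methylcyclopent-2-en-1-yl]-3-methylbut-3-en-2-one, via Weinreb amide 4 (not isolated)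
Conditions: MeNH(OMe)·HCl (1.5 equiv), i-PrMgCl (3.0 equiv), THF, −20 °C; then CH2=C(CH3)MgBr (2 equiv), 0 °C; aq. NH4Cl
Reagents that add atoms: isopropenylmagnesium bromide, CC(=C)[Mg]Br; N,O-dimethylhydroxylamine hydrochloride, CNOC.Cl (its atoms stay in 4 only)
Why: Acyl substitution through the Weinreb amide: the magnesium amide converts the ester into 4, whose chelated tetrahedral adduct with the alkenyl Grignard reagent collapses only on work-up, so addition stops at the ketone; the alkenyl bromide is inert under these conditions and no stereocentre is touched.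

Step 4
Reactants: 5 1-[(1R)-2-bromo-1-methylcyclopent-2-en-1-yl]-3-methylbut-3-en-2-one
Product: 6 (7aR)-5,7a-dimethyl-1,2,7,7a-tetrahydro-6H-inden-6-one (dienone with C4=C5 and C6=C8 and the C9 carbonyl)
Conditions: Pd(OAc)2 (10 mol%), tri(o-tolyl)phosphine (20 mol%), Et3N (2 equiv), MeCN, 80 °C
Reagents that add atoms: none
Why: Intramolecular Mizoroki–Heck reaction: oxidative addition at C5–Br, insertion of the enone with C5 bonding to the terminal β-carbon (the future C6; formal 6-endo mode, the conjugate-type regiochemistry of enone acceptors, whereas the 5-exo adduct would lack a syn β-hydrogen) and β-hydride elimination should give the linearly conjugated dienone without touching C1.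

Step 5
Reactants: 6 (7aR)-5,7a-dimethyl-1,2,7,7a-tetrahydro-6H-inden-6-one
Product: 7 (6R,7aR)-5,7a-dimethyl-2,6,7,7a-tetrahydro-1H-inden-6-ol (9β-dienol)
Conditions: catecholborane (1.5 equiv), (S)-1-methyl-3,3-diphenyltetrahydro-1H,3H-pyrrolo[1,2-c][1,3,2]oxazaborole (20 mol%), toluene, −78 °C; aq. NaOH
Reagents that add atoms: none
Why: CBS reduction of the enone carbonyl (1,2-selective): with the methyl-bearing alkenyl arm as the large group the (S)-catalyst should deliver hydride to the C9 face anti to the 1,3-related axial C15 methyl (reagent and substrate control matched), giving the 9β-alcohol.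

Step 6
Reactants: 7 (6R,7aR)-5,7a-dimethyl-2,6,7,7a-tetrahydro-1H-inden-6-ol
Product: 8 tricyclic cyclopropyl carbinol (C6–C7–C8 cyclopropane on the cyclohexane ring; C4=C5 retained; C9–OH, C7 and C15H3 all β)
Conditions: Et2Zn (2.5 equiv), CH2I2 (2.5 equiv), CH2Cl2, −20 → 0 °C; aq. NH4Cl/NaHCO3
Reagents that add atoms: diiodomethane, ICI
Why: Simmons–Smith cyclopropanation (Furukawa variant): the zinc alkoxide at C9 directs the carbenoid to the adjacent C6=C8 bond and to its own face, so C7 is delivered cis to the hydroxyl (β face) and sets C6 and C8 together, while the undirected C4=C5 bond reacts more slowly.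

Step 7
Reactants: 8 tricyclic cyclopropyl carbinol
Product: 9 C9 methyl ether of 8
Conditions: NaH, CH3I, THF, 0 °C → rt
Reagents that add atoms: iodomethane, CI
Why: Williamson etherification of the sodium alkoxide; the methyl ether masks C9–O during the oxidation and organometallic steps and later serves as the leaving group, and no stereocentre is affected.

Step 8
Reactants: 9 C9 methyl ether of 8
Product: 11 C4 α-alcohol with trans ring fusion (H5 α; 9β-OMe; β-cyclopropane), via alkylborane 10 (not isolated)
Conditions: BH3·THF (1.5 equiv), THF, 0 °C → rt; then NaOH (3 M), H2O2 (30%), 0 °C → rt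
Reagents that add atoms: hydrogen peroxide, OO; borane–tetrahydrofuran, B.C1CCOC1 (its boron stays in 10 only)
Why: Hydroboration–oxidation: boron adds to the less substituted C4 and hydrogen to C5, syn and from the α face opposite to the C15 methyl and the cyclopropane methylene, which should set the trans ring fusion (H5 anti to C15H3) and, after oxidation with retention, the 4α-hydroxyl.

Step 9
Reactants: 11 C4 α-alcohol
Product: 12 C4 ketone (trans-fused; 9β-OMe; β-cyclopropane)
Conditions: Dess–Martin periodinane (1.5 equiv), NaHCO3, CH2Cl2, 0 °C → rt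
Reagents that add atoms: none
Why: Dess–Martin oxidation under buffered, non-basic conditions converts the secondary alcohol into the cyclopentanone without epimerising the adjacent C5 ring-fusion centre.

Step 10
Reactants: 12 C4 ketone
Product: 13 tertiary alcohol (4β-OH, 4α-isopropyl; 9β-OMe; β-cyclopropane; trans-fused)
Conditions: i-PrMgCl (3 equiv), CeCl3 (3 equiv), THF, −78 °C; aq. NH4Cl
Reagents that add atoms: isopropylmagnesium chloride, CC(C)[Mg]Cl
Why: Organocerium 1,2-addition: the weakly basic cerium reagent suppresses enolisation towards C5 and reduction, and attacks the C4 carbonyl from the α face, opposite to the C15 methyl and the β-oriented C5–C6 bond, which should give the 4β-hydroxyl and 4α-isopropyl group.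

Step 11
Reactants: 13 tertiary alcohol
Product: 14 (3R,3aS,4R,8aR)-6,8a-dimethyl-3-(propan-2-yl)-1,2,3,3a,4,5,8,8a-octahydroazulene-3,4-diol (4β,6β-diol with C8=C9)
Conditions: 4-methylbenzenesulfonic acid monohydrate (0.2 equiv), 1,4-dioxane/H2O (3:1), 75 °C
Reagents that add atoms: water, O
Why: Acid protonates the C9 methoxy group and methanol leaves with σ-participation of the cyclopropane, giving a bisected cyclopropylcarbinyl (bicyclobutonium-type) cation with charge shared between C9, C6 and C7; water attacks the secondary C6 while the C6–C8 bond breaks and C8=C9 forms, so the six-membered ring C1–C5–C6–C8–C9–C10 becomes the cycloheptene C1–C5–C6–C7–C8–C9–C10. The closest known reaction type is the solvolytic cyclopropylcarbinyl-to-homoallyl rearrangement (i-steroid 6-methyl ether to 3β-hydroxy-Δ5-steroid, 2-norcaranyl to cyclohept-3-enyl, sabinene to terpinen-4-ol). No ring is closed: the seven-membered ring arises by scission of the zero-atom bridge of the bicyclo[4.1.0]heptane, a ring expansion by one carbon (C7). The only new stereocentre, C6, is set stereospecifically because the nucleophile must enter anti to the departing C6–C8 bond; with C7 on the β face (from step 6) this should place the C6 hydroxyl cis to C15H3 and to the C4 hydroxyl, while C1, C4 and C5 are spectators and the C9 configuration is erased. The step needs cleavage of the internal C6–C8 bond rather than the external C7–C8 bond (secondary versus primary cation character) and net capture at C6 rather than C9 (C9 capture only regenerates cyclopropyl carbinols that re-ionise, whereas the strain-free homoallylic alcohol is the thermodynamic sink). The aqueous medium with only catalytic sulfonic acid at moderate temperature should keep the tertiary C4 hydroxyl from E1 loss.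

Step 12
Reactants: 14 4β,6β-diol; 15 4-acetoxybenzoyl chloride
Product: 17 (3R,3aS,4R,8aR)-3-hydroxy-6,8a-dimethyl-3-(propan-2-yl)-1,2,3,3a,4,5,8,8a-octahydroazulen-4-yl 4-hydroxybenzoate (target), via aryl acetate 16 (not isolated)
Conditions: 15 (1.3 equiv), 4-(dimethylamino)pyridine (0.2 equiv), pyridine, CH2Cl2, 0 °C → rt; then pyrrolidine (3 equiv), 0 °C
Reagents that add atoms: none
Why: Nucleophilic acylation catalysed by 4-(dimethylamino)pyridine esterifies the only secondary hydroxyl (C6; the tertiary C4 hydroxyl does not react), and the phenolic acetate of 16, far more electrophilic than the hindered benzoate, is then removed in the same flask by aminolysis with pyrrolidine; no stereocentre is affected.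

Compound list
1 | 2-bromo-3-methylcyclopent-2-en-1-one | CC1=C(Br)C(=O)CC1 | starting material
2 | (R)-2-bromo-3-methylcyclopent-2-en-1-ol | O[C@@H]1CCC(C)=C1Br | intermediate
3 | ethyl 2-[(1R)-2-bromo-1-methylcyclopent-2-en-1-yl]acetate | CCOC(=O)C[C@@]1(C)CCC=C1Br | intermediate
4 | 2-[(1R)-2-bromo-1-methylcyclopent-2-en-1-yl]-N-methoxy-N-methylacetamide (Weinreb amide) | CON(C)C(=O)C[C@@]1(C)CCC=C1Br | intermediate
5 | 1-[(1R)-2-bromo-1-methylcyclopent-2-en-1-yl]-3-methylbut-3-en-2-one | CC(=C)C(=O)C[C@@]1(C)CCC=C1Br | intermediate
6 | (7aR)-5,7a-dimethyl-1,2,7,7a-tetrahydro-6H-inden-6-one | CC1=CC2=CCC[C@]2(C)CC1=O | intermediate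
7 | (6R,7aR)-5,7a-dimethyl-2,6,7,7a-tetrahydro-1H-inden-6-ol | CC1=CC2=CCC[C@]2(C)C[C@H]1O | intermediate
8 | tricyclic cyclopropyl carbinol: cyclohexane C1-C5-C6-C8-C9-C10 fused to cyclopentene C1-C2-C3-C4=C5 and to cyclopropane C6-C7-C8; C9-OH, C7 and C15H3 on the β face | C[C@]12C[C@H]1C1=CCC[C@]1(C)C[C@H]2O | intermediate
9 | C9 methyl ether of 8 | C[C@]12C[C@H]1C1=CCC[C@]1(C)C[C@H]2OC | intermediate
10 | C4 alkylborane from 9 (BH2 on C4 α, H5 α) | C[C@]12C[C@H]1[C@H]1[C@H](B)CC[C@]1(C)C[C@H]2OC | intermediate
11 | C4 α-alcohol: trans-fused, H5 α, 9β-OMe, β-cyclopropane | C[C@]12C[C@H]1[C@H]1[C@H](O)CC[C@]1(C)C[C@H]2OC | intermediate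
12 | C4 ketone: trans-fused, H5 α, 9β-OMe, β-cyclopropane | C[C@]12C[C@H]1[C@H]1C(=O)CC[C@]1(C)C[C@H]2OC | intermediate
13 | tertiary alcohol: 4β-OH, 4α-isopropyl, H5 α, 9β-OMe, β-cyclopropane | C[C@]12C[C@H]1[C@H]1[C@](O)(C(C)C)CC[C@]1(C)C[C@H]2OC | intermediate
14 | (3R,3aS,4R,8aR)-6,8a-dimethyl-3-(propan-2-yl)-1,2,3,3a,4,5,8,8a-octahydroazulene-3,4-diol | CC1=CC[C@@]2(C)CC[C@@](O)(C(C)C)[C@@H]2[C@H](O)C1 | intermediate
15 | 4-acetoxybenzoyl chloride | CC(=O)Oc1ccc(cc1)C(Cl)=O | starting material
16 | (3R,3aS,4R,8aR)-3-hydroxy-6,8a-dimethyl-3-(propan-2-yl)-1,2,3,3a,4,5,8,8a-octahydroazulen-4-yl 4-acetoxybenzoate | CC1=CC[C@@]2(C)CC[C@@](O)(C(C)C)[C@@H]2[C@H](OC(=O)c2ccc(OC(C)=O)cc2)C1 | intermediate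
17 | (3R,3aS,4R,8aR)-3-hydroxy-6,8a-dimethyl-3-(propan-2-yl)-1,2,3,3a,4,5,8,8a-octahydroazulen-4-yl 4-hydroxybenzoate | CC1=CC[C@@]2(C)CC[C@@](O)(C(C)C)[C@@H]2[C@H](OC(=O)c2ccc(O)cc2)C1 | target

Total step count: 12. Longest linear sequence: 12 steps (1 → 17; 15 is bought).

Steps most likely to fail

1. Step 4 (Heck ring closure). The insertion may run in the 5-exo sense (C5–C8 bond) and end in a neopentyl-type alkylpalladium that decomposes, or the double bonds may migrate under palladium hydride. The fallback sets out from ester 3 and returns at dienone 6. The same in situ Weinreb amide 4 is treated with EtMgBr instead of the alkenyl Grignard reagent to give the ethyl ketone 1-[(1R)-2-bromo-1-methylcyclopent-2-en-1-yl]butan-2-one F1. Reductive carbonylation of the alkenyl bromide (Pd(PPh3)4, CO 1 atm, Bu3SnH, THF, 50 °C) gives the keto enal (5R)-5-methyl-5-(2-oxobutyl)cyclopent-1-ene-1-carbaldehyde F2. Intramolecular aldol condensation (KOH, MeOH, rt) between the ketone α-carbon C8 and the aldehyde C6 closes the cyclohexenone; no epimerisable centre is involved.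

2. Step 11 (ring expansion). The delocalised cation may be intercepted at C7 by the neighbouring tertiary C4 hydroxyl (cyclic ether), that hydroxyl may be lost under acid, or the cation may lose a proton to dienes. The fallback sets out from ketone 12 and returns at diol 14 by inverting the order of steps 10 and 11. The same aqueous acid treatment of 12, which has no tertiary hydroxyl, should give the ring-expanded β-hydroxy ketone (3aS,4R,8aR)-4-hydroxy-6,8a-dimethyl-3,3a,4,5,8,8a-hexahydroazulen-1(2H)-one F3. Addition of i-PrMgCl/CeCl3 (excess, THF, −78 °C) to the C4 carbonyl from the α face then gives 14.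

3. Step 10 (isopropyl addition). The hindered ketone may be reduced by β-hydride transfer from the isopropyl reagent, or enolised with loss of the trans ring fusion at C5. The fallback sets out from ketone 12 and returns at 13. The smaller sp2 nucleophile CH2=C(CH3)Li with CeCl3 (THF, −78 °C), which has no β-hydrogen to transfer, is added from the same α face to give the isopropenyl carbinol (4β-OH, 4α-isopropenyl analogue of 13) F4. Homogeneous hydrogenation of the 1,1-disubstituted alkene (RhCl(PPh3)3, H2 1 atm, benzene, rt) leaves the cyclopropane and the methyl ether intact.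

Further compounds
F1 | step 4 | 1-[(1R)-2-bromo-1-methylcyclopent-2-en-1-yl]butan-2-one | CCC(=O)C[C@@]1(C)CCC=C1Br
F2 | step 4 | (5R)-5-methyl-5-(2-oxobutyl)cyclopent-1-ene-1-carbaldehyde | CCC(=O)C[C@@]1(C)CCC=C1C=O
F3 | step 11 | (3aS,4R,8aR)-4-hydroxy-6,8a-dimethyl-3,3a,4,5,8,8a-hexahydroazulen-1(2H)-one | CC1=CC[C@@]2(C)CCC(=O)[C@@H]2[C@H](O)C1
F4 | step 10 | isopropenyl carbinol: 4β-OH, 4α-(prop-1-en-2-yl), H5 α, 9β-OMe, β-cyclopropane | C[C@]12C[C@H]1[C@H]1[C@](O)(C(C)=C)CC[C@]1(C)C[C@H]2OC
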